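**Plan**

- Retrosynthesis: the four O-benzyl groups are cut first, then the bond between C2 of the flavone pyranone ring and the para carbon of the phenoxy ring (C2-zincation/Negishi). Next come the C2–C1' bond of the flavanone (asymmetric 1,4-addition), the C–B bond of the catechol-derived ring, and last the diaryl ether C–O bond.
- Forward: a diaryl ether linchpin is made (Chan–Lam), iodinated para to OBn and turned into a boronic acid. That acid adds to C2 of 5-(benzyloxy)-7-methoxychromone and so creates the flavanone. C2 of 5,7-bis(benzyloxy)chromone is then zincated and coupled to the aryl bromide, and hydrogenolysis finishes the route.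
- Enabling feature: in the apigenin half, C2–H of the 4H-chromen-4-one ring is bonded to ring oxygen O1 and is the β-carbon of the C2=C3–C4=O vinylogous ester. It is the most acidic C–H of that bicycle, so it is metalated directly and needs no leaving group. The same carbon acts as the electrophilic β-position in the other chromone.
- Both C2–aryl bonds therefore come from unfunctionalised chromone C2 positions, and each heterocycle enters at its final oxidation level (flavone versus flavanone), so no late oxidation has to tell them apart.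
- Stereochemistry: the only stereocentre, C2 of the flavanone (S), is set by the chiral bisphosphine–Rh catalyst in step 6. All later steps are non-basic (organozinc coupling, neutral hydrogenolysis).

Key step: step 8

Remark: the target SMILES corresponds to the (2S)-flavanone, and the route is planned for this enantiomer.
Remark: the sense of induction in step 6 is assigned by analogy with (S)-configured atropisomeric bisphosphine–Rh(I) catalysts on cyclic enones; the antipodal ligand would be used if the product analysis showed the opposite sense.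
Remark: acetophenones 8 and 13 are taken as purchased materials.

**Route**

Step 1
Reactants: 1 2-(benzyloxy)phenol; 2 (4-bromophenyl)boronic acid
Product: 3 1-(benzyloxy)-2-(4-bromophenoxy)benzene
Conditions: Cu(OAc)2 (20 mol %), pyridine, 4 Å MS, CH2Cl2, O2 (1 atm), rt
Reagents that add atoms: none
Why: Chan–Lam oxidative C–O coupling forms the diaryl ether at room temperature through a copper phenoxide/aryl intermediate and leaves the C–Br bond untouched.

Step 2
Reactants: 3 1-(benzyloxy)-2-(4-bromophenoxy)benzene
Product: 4 1-(benzyloxy)-2-(4-bromophenoxy)-4-iodobenzene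
Conditions: NIS, TFA (cat.), MeCN, 0 °C → rt
Reagents that add atoms: N-iodosuccinimide, O=C1CCC(=O)N1I
Why: Electrophilic aromatic iodination should go para to the benzyloxy group, the stronger donor on the catechol ring (alkoxy over aryloxy), while the bromophenoxy ring is deactivated and para-blocked.

Step 3
Reactants: 4 1-(benzyloxy)-2-(4-bromophenoxy)-4-iodobenzene
Product: 7 [4-(benzyloxy)-3-(4-bromophenoxy)phenyl]boronic acid, via arylmagnesium chloride 5 (not isolated), via dimethyl arylboronate 6 (not isolated)
Conditions: i-PrMgCl·LiCl, THF, −15 °C → rt; B(OMe)3, −78 °C → rt; 1 M HCl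
Reagents that add atoms: trimethyl borate, COB(OC)OC; water, O; i-PrMgCl·LiCl, CC(C)[Mg]Cl.[Li]Cl (its MgCl stays only in intermediate 5)
Why: Iodine–magnesium exchange with the turbo-Grignard reagent is much faster at C–I than at the electron-rich C–Br, and the aryl Grignard is trapped by the borate and hydrolysed to the boronic acid (standard exchange/borylation).

Step 4
Reactants: 8 1-(2,6-dihydroxy-4-methoxyphenyl)ethan-1-one
Product: 9 1-[2-(benzyloxy)-6-hydroxy-4-methoxyphenyl]ethan-1-one
Conditions: BnBr (1.05 equiv), K2CO3, acetone, reflux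
Reagents that add atoms: benzyl bromide, BrCc1ccccc1
Why: Williamson etherification should stop at the mono-ether because the remaining phenol is held in a hydrogen bond to the acetyl carbonyl and is alkylated far more slowly.

Step 5
Reactants: 9 1-[2-(benzyloxy)-6-hydroxy-4-methoxyphenyl]ethan-1-one
Product: 11 5-(benzyloxy)-7-methoxy-4H-chromen-4-one, via enaminone 10 (not isolated)
Conditions: DMF-DMA, toluene, 100 °C; then 2 M HCl, CH2Cl2, rt
Reagents that add atoms: N,N-dimethylformamide dimethyl acetal, COC(OC)N(C)C
Why: Condensation of the methyl ketone with the amide acetal gives the β-(dimethylamino)enone, and acid promotes addition–elimination by the free ortho-phenol with loss of dimethylamine (enaminone chromone synthesis).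

Step 6
Reactants: 7 [4-(benzyloxy)-3-(4-bromophenoxy)phenyl]boronic acid; 11 5-(benzyloxy)-7-methoxy-4H-chromen-4-one
Product: 12 (2S)-5-(benzyloxy)-2-[4-(benzyloxy)-3-(4-bromophenoxy)phenyl]-7-methoxy-2,3-dihydro-4H-chromen-4-one
Conditions: [Rh(OH)(cod)]2 (3 mol %), (S)-MeO-F12-BIPHEP (6.6 mol %), CH2Cl2–H2O, 25 °C
Reagents that add atoms: none
Why: Rh(I)-catalysed asymmetric 1,4-addition of an arylboronic acid to a chromone (Hayashi–Miyaura type) places the aryl group on C2 and water protonates the rhodium enolate at C3; the C2 stereocentre is set by the electron-poor (S)-bisphosphine, which should expose the enone face leading to the (2S)-flavanone, and the aryl C–Br bond is inert to Rh(I) at this temperature.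

Step 7
Reactants: 13 1-[2,4-bis(benzyloxy)-6-hydroxyphenyl]ethan-1-one
Product: 15 5,7-bis(benzyloxy)-4H-chromen-4-one, via enaminone 14 (not isolated)
Conditions: DMF-DMA, toluene, 100 °C; then 2 M HCl, CH2Cl2, rt
Reagents that add atoms: N,N-dimethylformamide dimethyl acetal, COC(OC)N(C)C
Why: The same enaminone chromone synthesis as in step 5 should give the C2/C3-unsubstituted chromone with both remaining phenols masked as benzyl ethers.

Step 8
Reactants: 15 5,7-bis(benzyloxy)-4H-chromen-4-one (1.5 equiv); 12 (2S)-5-(benzyloxy)-2-[4-(benzyloxy)-3-(4-bromophenoxy)phenyl]-7-methoxy-2,3-dihydro-4H-chromen-4-one (1.0 equiv)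
Product: 17 (2S)-5-(benzyloxy)-2-{4-(benzyloxy)-3-[4-(5,7-bis(benzyloxy)-4-oxo-4H-chromen-2-yl)phenoxy]phenyl}-7-methoxy-2,3-dihydro-4H-chromen-4-one, via chromon-2-ylzinc chloride 16 (not isolated)
Conditions: TMPZnCl·LiCl (1.4 equiv), THF, 25 °C; then 12, Pd(OAc)2 (3 mol %), SPhos (6 mol %), THF, 25 → 50 °C
Reagents that add atoms: TMPZnCl·LiCl, CC1(C)CCCC(C)(C)N1[Zn]Cl.[Li]Cl (its ZnCl stays only in intermediate 16)
Why: The Lewis-acid-free zinc amide removes the C2–H of 15, which is acidified by ring oxygen O1 and by its β-position in the C2=C3–C4=O vinylogous ester, to give chromon-2-ylzinc chloride 16; this enters a Pd(0)/SPhos cycle of oxidative addition into the C–Br bond of 12, zinc-to-palladium transmetalation and reductive elimination that forms the C2–aryl bond. The closest known reaction type is the Negishi cross-coupling of C2-zincated chromones with aryl halides to give flavones. No ring is closed and no stereocentre is formed. Site selectivity for C2 over C3, C6 and C8 rests on the acidity of C2–H in the absence of MgCl2, which would steer the base to C3 through carbonyl complexation, and on benzyl ethers being poor directing groups for a zinc amide. Chemoselectivity rests on the low basicity and nucleophilicity of the heteroarylzinc chloride, which should neither add to the C4 ketone of 12 nor enolise its C3, so the base-labile C2 stereocentre is carried through; the amide base is consumed by the slight excess of 15 before 12 is added. The coupling delivers the full skeleton with the flavone already at its oxidation level, so no dehydrogenation has to discriminate between the two heterocycles.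

Step 9
Reactants: 17 (2S)-5-(benzyloxy)-2-{4-(benzyloxy)-3-[4-(5,7-bis(benzyloxy)-4-oxo-4H-chromen-2-yl)phenoxy]phenyl}-7-methoxy-2,3-dihydro-4H-chromen-4-one
Product: 18 (2S)-2-{3-[4-(5,7-dihydroxy-4-oxo-4H-chromen-2-yl)phenoxy]-4-hydroxyphenyl}-5-hydroxy-7-methoxy-2,3-dihydro-4H-chromen-4-one
Conditions: H2 (1 atm), 10% Pd/C, EtOAc–MeOH, rt
Reagents that add atoms: none
Why: Neutral hydrogenolysis should cleave the four aryl benzyl ethers and leave the aryl methyl ether, the diaryl ether, the more slowly reduced flavone C2=C3 bond and, in the absence of acid or base, the flavanone stereocentre.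

**Compound list**

1 | 2-(benzyloxy)phenol | Oc1ccccc1OCc1ccccc1 | starting material
2 | (4-bromophenyl)boronic acid | OB(O)c1ccc(Br)cc1 | starting material
3 | 1-(benzyloxy)-2-(4-bromophenoxy)benzene | Brc1ccc(Oc2ccccc2OCc2ccccc2)cc1 | intermediate
4 | 1-(benzyloxy)-2-(4-bromophenoxy)-4-iodobenzene | Brc1ccc(Oc2cc(I)ccc2OCc2ccccc2)cc1 | intermediate
5 | [4-(benzyloxy)-3-(4-bromophenoxy)phenyl]magnesium chloride (LiCl complex) | Cl[Mg]c1ccc(OCc2ccccc2)c(Oc2ccc(Br)cc2)c1 | intermediate (not isolated)
6 | dimethyl [4-(benzyloxy)-3-(4-bromophenoxy)phenyl]boronate | COB(OC)c1ccc(OCc2ccccc2)c(Oc2ccc(Br)cc2)c1 | intermediate (not isolated)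
7 | [4-(benzyloxy)-3-(4-bromophenoxy)phenyl]boronic acid | OB(O)c1ccc(OCc2ccccc2)c(Oc2ccc(Br)cc2)c1 | intermediate
8 | 1-(2,6-dihydroxy-4-methoxyphenyl)ethan-1-one | CC(=O)c1c(O)cc(OC)cc1O | starting material
9 | 1-[2-(benzyloxy)-6-hydroxy-4-methoxyphenyl]ethan-1-one | CC(=O)c1c(O)cc(OC)cc1OCc1ccccc1 | intermediate
10 | (E)-1-[2-(benzyloxy)-6-hydroxy-4-methoxyphenyl]-3-(dimethylamino)prop-2-en-1-one | CN(C)/C=C/C(=O)c1c(O)cc(OC)cc1OCc1ccccc1 | intermediate (not isolated)
11 | 5-(benzyloxy)-7-methoxy-4H-chromen-4-one | O=c1ccoc2cc(OC)cc(OCc3ccccc3)c12 | intermediate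
12 | (2S)-5-(benzyloxy)-2-[4-(benzyloxy)-3-(4-bromophenoxy)phenyl]-7-methoxy-2,3-dihydro-4H-chromen-4-one | COc1cc(OCc2ccccc2)c3c(c1)O[C@H](c1ccc(OCc2ccccc2)c(Oc2ccc(Br)cc2)c1)CC3=O | intermediate
13 | 1-[2,4-bis(benzyloxy)-6-hydroxyphenyl]ethan-1-one | CC(=O)c1c(O)cc(OCc2ccccc2)cc1OCc1ccccc1 | starting material
14 | (E)-1-[2,4-bis(benzyloxy)-6-hydroxyphenyl]-3-(dimethylamino)prop-2-en-1-one | CN(C)/C=C/C(=O)c1c(O)cc(OCc2ccccc2)cc1OCc1ccccc1 | intermediate (not isolated)
15 | 5,7-bis(benzyloxy)-4H-chromen-4-one | O=c1ccoc2cc(OCc3ccccc3)cc(OCc3ccccc3)c12 | intermediate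
16 | [5,7-bis(benzyloxy)-4-oxo-4H-chromen-2-yl]zinc chloride (LiCl complex) | Cl[Zn]c1cc(=O)c2c(OCc3ccccc3)cc(OCc3ccccc3)cc2o1 | intermediate (not isolated)
17 | (2S)-5-(benzyloxy)-2-{4-(benzyloxy)-3-[4-(5,7-bis(benzyloxy)-4-oxo-4H-chromen-2-yl)phenoxy]phenyl}-7-methoxy-2,3-dihydro-4H-chromen-4-one | COc1cc(OCc2ccccc2)c3c(c1)O[C@H](c1ccc(OCc2ccccc2)c(Oc2ccc(cc2)-c2cc(=O)c4c(OCc5ccccc5)cc(OCc5ccccc5)cc4o2)c1)CC3=O | intermediate
18 | (2S)-2-{3-[4-(5,7-dihydroxy-4-oxo-4H-chromen-2-yl)phenoxy]-4-hydroxyphenyl}-5-hydroxy-7-methoxy-2,3-dihydro-4H-chromen-4-one | COc1cc(O)c2c(c1)O[C@H](c1ccc(O)c(Oc3ccc(-c4cc(=O)c5c(O)cc(O)cc5o4)cc3)c1)CC2=O | target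

**Summary**

Total step count: 9. Longest linear sequence: 6 steps (1, 2, 3, 6, 8, 9).

**Steps most likely to fail**

Step 8. The metalation may occur at a site other than C2 of 15, the electron-poor heteroarylzinc may transmetalate or couple sluggishly, or residual amide base may erode the flavanone stereocentre through reversible ring opening to the chalcone. The fallback fixes the C2 substituent by ring construction and couples without base. It sets out from bromide 12 and acetophenone 13 and returns to the route at 17. Miyaura borylation of 12 (B2pin2, PdCl2(dppf), KOAc, dioxane, 80 °C) would give the arylboronic acid pinacol ester F1. Separately, 13 would be condensed with carbon disulfide (KOt-Bu, THF) to 5,7-bis(benzyloxy)-4-hydroxy-2H-chromene-2-thione F2, which would be S-methylated (MeI, K2CO3, acetone) to 5,7-bis(benzyloxy)-2-(methylsulfanyl)-4H-chromen-4-one F3. A Liebeskind–Srogl coupling of F1 with F3 (Pd2(dba)3, tri(2-furyl)phosphine, CuTC, THF, 50 °C; the pinacol ester is a slower but competent partner) would form the same C2–aryl bond under neutral conditions and give 17.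

Step 6. Turnover on the electron-rich, peri-substituted chromone may be low, the rhodium enolate may open to the 2'-hydroxychalcone, the electron-rich boronic acid may protodeboronate, or facial selectivity may be insufficient. The fallback builds the flavanone by the chalcone route and obtains the enantiomer by separation. It sets out from iodide 4 (through Grignard reagent 5) and acetophenone 9 and returns at 12. Quenching 5 with DMF would give 4-(benzyloxy)-3-(4-bromophenoxy)benzaldehyde F4. Claisen–Schmidt condensation of F4 with 9 (KOH, EtOH, rt) would give (E)-1-[2-(benzyloxy)-6-hydroxy-4-methoxyphenyl]-3-[4-(benzyloxy)-3-(4-bromophenoxy)phenyl]prop-2-en-1-one F5. Intramolecular oxa-Michael addition (NaOAc, EtOH, reflux) would give the racemic flavanone F6. Preparative chromatography on a chiral stationary phase would deliver the (2S)-enantiomer 12; the unwanted half of F6 can be re-equilibrated with base and recycled.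

Step 9. The flavone C2=C3 bond may be saturated, the benzylic C2–O1 bond of the flavanone may be opened by hydrogenolysis, or the reaction may stall at partially benzylated stages as the polyphenol adsorbs on the catalyst. The fallback is non-reductive and goes from 17 directly to 18: BCl3 with pentamethylbenzene as benzyl-cation scavenger, CH2Cl2, −78 °C. This Lewis-acid-assisted dealkylation should cleave the aryl benzyl ethers and leave the non-peri 7-methyl ether, both enone systems and the benzylic C–O bond untouched. No new compound is made.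

**Further compounds**

F1 | step 8 | (2S)-5-(benzyloxy)-2-{4-(benzyloxy)-3-[4-(4,4,5,5-tetramethyl-1,3,2-dioxaborolan-2-yl)phenoxy]phenyl}-7-methoxy-2,3-dihydro-4H-chromen-4-one | COc1cc(OCc2ccccc2)c3c(c1)O[C@H](c1ccc(OCc2ccccc2)c(Oc2ccc(cc2)B2OC(C)(C)C(C)(C)O2)c1)CC3=O
F2 | step 8 | 5,7-bis(benzyloxy)-4-hydroxy-2H-chromene-2-thione | S=c1cc(O)c2c(OCc3ccccc3)cc(OCc3ccccc3)cc2o1
F3 | step 8 | 5,7-bis(benzyloxy)-2-(methylsulfanyl)-4H-chromen-4-one | CSc1cc(=O)c2c(OCc3ccccc3)cc(OCc3ccccc3)cc2o1
F4 | step 6 | 4-(benzyloxy)-3-(4-bromophenoxy)benzaldehyde | O=Cc1ccc(OCc2ccccc2)c(Oc2ccc(Br)cc2)c1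
F5 | step 6 | (E)-1-[2-(benzyloxy)-6-hydroxy-4-methoxyphenyl]-3-[4-(benzyloxy)-3-(4-bromophenoxy)phenyl]prop-2-en-1-one | COc1cc(O)c(C(=O)/C=C/c2ccc(OCc3ccccc3)c(Oc3ccc(Br)cc3)c2)c(OCc2ccccc2)c1
F6 | step 6 | rac-5-(benzyloxy)-2-[4-(benzyloxy)-3-(4-bromophenoxy)phenyl]-7-methoxy-2,3-dihydro-4H-chromen-4-one | COc1cc(OCc2ccccc2)c3c(c1)OC(c1ccc(OCc2ccccc2)c(Oc2ccc(Br)cc2)c1)CC3=O
F0 | step 9 | none | none
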